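**Assumption:** cembrane numbering is used (C1 = ring CH bearing the acrylate carbon C15; lactone C16(=O)–O–C12). The SMILES then reads as (1R,3R,4E,7E,11S,12R), and that is the isomer made. The route is a paper design; no step has been run.

## Retrosynthetic overview

1. C3–C4: Nozaki–Hiyama–Kishi (NHK) macrocyclisation closes the 14-membered ring (second ring, formed last); oxidation and CBS reduction then fix C3.
2. C8–C9: B-alkyl Suzuki coupling with the symmetric linchpin (2E,5E)-2,6-diiodohepta-2,5-diene supplies C4–C8 and both E-olefins of the skipped diene.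
3. ε-Lactone (first ring): 7-exo opening of an (11S,12S)-epoxide at C12 by the C16 acid, with inversion; the epoxide comes from Sharpless epoxidation, so C11 and C12 are reagent-controlled.
4. (R)-Limonene supplies C1 (stereocentre), C2, C3, C11–C17: ozonolysis, methyl ketone → alkyne → Zr-carboalumination/CH2O (E-C11=C12, C10), then isopropenyl → acrylic acid by SeO2 and Pinnick oxidation.

## Route

**Step 1**
Reactants: 1 (1-bromobut-2-yne); 2 (prop-1-ynylmagnesium bromide)
Product: 3 (hepta-2,5-diyne)
Conditions: CuCl (10 mol %), THF, 0 → 50 °C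
Reagents that add atoms: none (both partners are numbered reactants)
Why: Cu(I)-catalysed SN2 coupling of a propargylic bromide with an alkynyl Grignard gives the skipped diyne.

**Step 2**
Reactants: 3 (hepta-2,5-diyne)
Product: 4 ((2E,5E)-2,6-diiodohepta-2,5-diene)
Conditions: Cp2Zr(H)Cl (3 equiv), THF, rt → 45 °C; then I2, 0 °C
Reagents that add atoms: iodine, II
Why: double syn-hydrozirconation (Schwartz), equilibrated so Zr sits on the less hindered methyl-bearing carbon, then iodinolysis with retention gives the E,E-bis(vinyl iodide); about 9:1 regioselectivity per alkyne is expected, so minor isomers must be removed.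

**Step 3**
Reactants: 5 ((R)-(+)-limonene)
Product: 6 ((5R)-7,7-dimethoxy-5-(prop-1-en-2-yl)heptan-2-one)
Conditions: O3 (1 equiv, Sudan III indicator), CH2Cl2/MeOH, −78 °C; TsOH (cat.), rt; then Me2S, NaHCO3
Reagents that add atoms: ozone, [O-][O+]=O; methanol, CO
Why: chemoselective ozonolysis of the electron-rich trisubstituted ring alkene, with acid/MeOH trapping of the aldehyde terminus as its dimethyl acetal; the limonene stereocentre becomes C1 (R).

**Step 4**
Reactants: 6
Product: 7 ((5R)-7,7-dimethoxy-5-(prop-1-en-2-yl)hept-1-yne)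
Conditions: LDA, THF, −78 °C; ClP(O)(OEt)2; then LDA (2.3 equiv), −78 °C → rt
Reagents that add atoms: none
Why: Negishi methyl ketone → terminal alkyne conversion via the kinetic enol phosphate and elimination; the former ketone methyl becomes C11.

**Step 5**
Reactants: 7
Product: 8 ((2E,6R)-8,8-dimethoxy-3-methyl-6-(prop-1-en-2-yl)oct-2-en-1-ol)
Conditions: Me3Al, Cp2ZrCl2 (cat.), H2O (1 equiv), CH2Cl2, −20 °C; then n-BuLi, (CH2O)n, THF, −78 °C → rt
Reagents that add atoms: trimethylaluminium, C[Al](C)C; formaldehyde, C=O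
Why: Zr-catalysed syn-carboalumination (Negishi; water-accelerated variant to spare the acetal) places Me on C12 and Al on C11, and trapping the alanate with formaldehyde gives the E-allylic alcohol stereospecifically.

**Step 6**
Reactants: 8
Product: 9 ([(2S,3S)-3-[(3R)-5,5-dimethoxy-3-(prop-1-en-2-yl)pentyl]-3-methyloxiran-2-yl]methanol)
Conditions: Ti(OiPr)4, L-(+)-DET, t-BuOOH, 4 Å MS, CH2Cl2, −20 °C
Reagents that add atoms: tert-butyl hydroperoxide, CC(C)(C)OO
Why: Sharpless asymmetric epoxidation of a geraniol-type allylic alcohol; L-(+)-tartrate gives the (2S,3S)-epoxide (11S,12S) under reagent control, and the isopropenyl group is not an allylic alcohol so it is untouched.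

**Step 7**
Reactants: 9
Product: 10 ((2R,3S)-3-[(3R)-5,5-dimethoxy-3-(prop-1-en-2-yl)pentyl]-3-methyloxirane-2-carbaldehyde)
Conditions: SO3·pyridine, DMSO, i-Pr2NEt, CH2Cl2, 0 °C
Reagents that add atoms: none
Why: Parikh–Doering oxidation gives the epoxy aldehyde without epimerisation or epoxide opening (the 2S → 2R change is a CIP priority change only).

**Step 8**
Reactants: 10
Product: 11 ((2S,3S)-2-[(3R)-5,5-dimethoxy-3-(prop-1-en-2-yl)pentyl]-3-ethenyl-2-methyloxirane)
Conditions: Ph3PCH3Br, KHMDS, THF, −78 → 0 °C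
Reagents that add atoms: methyltriphenylphosphonium bromide, C[P+](c1ccccc1)(c1ccccc1)c1ccccc1.[Br-]
Why: Wittig methylenation installs C9 as a terminal vinyl group.

**Step 9**
Reactants: 11
Product: 12 ((3R)-3-{2-[(2S,3S)-3-ethenyl-2-methyloxiran-2-yl]ethyl}-5,5-dimethoxy-2-methylidenepentanal)
Conditions: SeO2 (0.5 equiv), t-BuOOH, CH2Cl2, rt; crude alcohol/enal mixture then MnO2, CH2Cl2 (telescoped)
Reagents that add atoms: selenium dioxide, O=[Se]=O (reoxidised by t-BuOOH, CC(C)(C)OO)
Why: SeO2 allylic oxidation (ene/[2,3]) of the isopropenyl methyl (CH3 preferred over the allylic methine), which is the only oxidisable alkene at this stage since the vinyl group has no reactive allylic C–H; MnO2 converges the mixture on the enal.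

**Step 10**
Reactants: 12
Product: 13 ((3R)-3-{2-[(2S,3S)-3-ethenyl-2-methyloxiran-2-yl]ethyl}-5,5-dimethoxy-2-methylidenepentanoic acid)
Conditions: NaClO2, NaH2PO4, 2-methyl-2-butene, t-BuOH/H2O, 0 °C
Reagents that add atoms: sodium chlorite, [Na+].[O-]Cl=O
Why: Pinnick oxidation takes the enal to the acrylic acid under buffered conditions that the epoxide and acetal should tolerate.

**Step 11**
Reactants: 13
Product: 14 ((4R,7R)-4-(2,2-dimethoxyethyl)-7-[(1S)-1-hydroxyprop-2-en-1-yl]-7-methyl-3-methylideneoxepan-2-one)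
Conditions: PPTS (10 mol %), CH2Cl2, 0 °C → rt
Reagents that add atoms: none
Why: acid-catalysed intramolecular 7-exo epoxide opening by the carboxylic acid at the tertiary C12 with inversion (12S → 12R) forms the α-methylene-ε-lactone, leaving C11–OH with retained (S) configuration.

**Step 12**
Reactants: 14
Product: 15 ((1S)-1-[(2R,5R)-5-(2,2-dimethoxyethyl)-2-methyl-6-methylidene-7-oxooxepan-2-yl]prop-2-en-1-yl acetate)
Conditions: Ac2O, DMAP, pyridine, CH2Cl2, 0 °C → rt
Reagents that add atoms: acetic anhydride, CC(=O)OC(C)=O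
Why: DMAP-catalysed acetylation of the only free hydroxyl gives the C11 acetate.

**Step 13**
Reactants: 15; 4 (3 equiv, excess recovered)
Product: 16 ((1S,4E,7E)-1-[(2R,5R)-5-(2,2-dimethoxyethyl)-2-methyl-6-methylidene-7-oxooxepan-2-yl]-8-iodo-4-methylnona-4,7-dien-1-yl acetate)
Conditions: 9-BBN, THF, 0 °C → rt; then 4, Pd(dppf)Cl2 (10 mol %), AsPh3, Cs2CO3, DMF/H2O, rt
Reagents that add atoms: none (9-BBN adds only H; 4 is a numbered reactant)
Why: anti-Markovnikov hydroboration of the terminal vinyl group (the conjugated exo-methylene is deactivated), then B-alkyl Suzuki mono-coupling with retention forms C8–C9 and the E-C7=C8 olefin, leaving the second E-vinyl iodide.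

**Step 14**
Reactants: 16
Product: 17 ((1S,4E,7E)-8-iodo-4-methyl-1-[(2R,5R)-2-methyl-6-methylidene-7-oxo-5-(2-oxoethyl)oxepan-2-yl]nona-4,7-dien-1-yl acetate)
Conditions: PPTS, acetone/H2O, 50 °C
Reagents that add atoms: water, O
Why: mild acetal hydrolysis frees the C3 aldehyde without touching the lactone, acetate or skipped diene.

**Step 15**
Reactants: 17
Product: 18 (macrocyclic allylic alcohol, mixture of C3 epimers)
Conditions: CrCl2 (10 equiv), NiCl2 (cat.), DMSO/THF, rt, 2 mM, slow addition
Reagents that add atoms: none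
Why: intramolecular Nozaki–Hiyama–Kishi vinyl iodide/aldehyde coupling closes the 14-membered ring at C3–C4 with retention of the E-olefin and tolerates the ester functions; C3 selectivity is not relied upon.

**Step 16**
Reactants: 18
Product: 19 ((1R,4E,7E,11S,12R)-11-acetoxy-3-oxocembra-4,7,15(17)-trien-16,12-olide; the C3 ketone)
Conditions: Dess–Martin periodinane, NaHCO3, CH2Cl2, 0 °C
Reagents that add atoms: none
Why: buffered oxidation converges both C3 epimers on one α-methyl enone without moving the skipped diene into conjugation.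

**Step 17**
Reactants: 19
Product: 20 (target)
Conditions: (S)-Me-CBS (1.5 equiv), catecholborane, toluene, −78 °C
Reagents that add atoms: none
Why: Corey–Bakshi–Shibata reduction with the α-methyl alkenyl group as the large substituent delivers hydride to give the (3R)-allylic alcohol under reagent control; catecholborane at −78 °C should spare the lactone, acetate and exo-methylene.

## Compound list

1 | 1-bromobut-2-yne | CC#CCBr | starting material
2 | prop-1-ynylmagnesium bromide | CC#C[Mg]Br | starting material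
3 | hepta-2,5-diyne | CC#CCC#CC | intermediate
4 | (2E,5E)-2,6-diiodohepta-2,5-diene | C/C(I)=C\C/C=C(\C)I | intermediate
5 | (R)-(+)-limonene | CC1=CC[C@@H](CC1)C(C)=C | starting material
6 | (5R)-7,7-dimethoxy-5-(prop-1-en-2-yl)heptan-2-one | CC(=O)CC[C@H](CC(OC)OC)C(C)=C | intermediate
7 | (5R)-7,7-dimethoxy-5-(prop-1-en-2-yl)hept-1-yne | C#CCC[C@H](CC(OC)OC)C(C)=C | intermediate
8 | (2E,6R)-8,8-dimethoxy-3-methyl-6-(prop-1-en-2-yl)oct-2-en-1-ol | OC/C=C(\C)CC[C@H](CC(OC)OC)C(C)=C | intermediate
9 | [(2S,3S)-3-[(3R)-5,5-dimethoxy-3-(prop-1-en-2-yl)pentyl]-3-methyloxiran-2-yl]methanol | OC[C@@H]1O[C@@]1(C)CC[C@H](CC(OC)OC)C(C)=C | intermediate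
10 | (2R,3S)-3-[(3R)-5,5-dimethoxy-3-(prop-1-en-2-yl)pentyl]-3-methyloxirane-2-carbaldehyde | O=C[C@@H]1O[C@@]1(C)CC[C@H](CC(OC)OC)C(C)=C | intermediate
11 | (2S,3S)-2-[(3R)-5,5-dimethoxy-3-(prop-1-en-2-yl)pentyl]-3-ethenyl-2-methyloxirane | C=C[C@@H]1O[C@@]1(C)CC[C@H](CC(OC)OC)C(C)=C | intermediate
12 | (3R)-3-{2-[(2S,3S)-3-ethenyl-2-methyloxiran-2-yl]ethyl}-5,5-dimethoxy-2-methylidenepentanal | C=C[C@@H]1O[C@@]1(C)CC[C@H](CC(OC)OC)C(=C)C=O | intermediate
13 | (3R)-3-{2-[(2S,3S)-3-ethenyl-2-methyloxiran-2-yl]ethyl}-5,5-dimethoxy-2-methylidenepentanoic acid | C=C[C@@H]1O[C@@]1(C)CC[C@H](CC(OC)OC)C(=C)C(O)=O | intermediate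
14 | (4R,7R)-4-(2,2-dimethoxyethyl)-7-[(1S)-1-hydroxyprop-2-en-1-yl]-7-methyl-3-methylideneoxepan-2-one | C=C1C(=O)O[C@](C)(CC[C@@H]1CC(OC)OC)[C@@H](O)C=C | intermediate
15 | (1S)-1-[(2R,5R)-5-(2,2-dimethoxyethyl)-2-methyl-6-methylidene-7-oxooxepan-2-yl]prop-2-en-1-yl acetate | C=C1C(=O)O[C@](C)(CC[C@@H]1CC(OC)OC)[C@@H](OC(C)=O)C=C | intermediate
16 | (1S,4E,7E)-1-[(2R,5R)-5-(2,2-dimethoxyethyl)-2-methyl-6-methylidene-7-oxooxepan-2-yl]-8-iodo-4-methylnona-4,7-dien-1-yl acetate | C=C1C(=O)O[C@](C)(CC[C@@H]1CC(OC)OC)[C@@H](OC(C)=O)CC/C(C)=C/C/C=C(\C)I | intermediate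
17 | (1S,4E,7E)-8-iodo-4-methyl-1-[(2R,5R)-2-methyl-6-methylidene-7-oxo-5-(2-oxoethyl)oxepan-2-yl]nona-4,7-dien-1-yl acetate | C=C1C(=O)O[C@](C)(CC[C@@H]1CC=O)[C@@H](OC(C)=O)CC/C(C)=C/C/C=C(\C)I | intermediate
18 | macrocyclic allylic alcohol, C3 epimer mixture (1R,11S,12R; 3RS) | C=C1C(=O)O[C@]2(C)CC[C@@H]1CC(O)/C(C)=C/C/C=C(\C)CC[C@@H]2OC(C)=O | intermediate
19 | 3-oxo macrocycle (1R,4E,7E,11S,12R) | C=C1C(=O)O[C@]2(C)CC[C@@H]1CC(=O)/C(C)=C/C/C=C(\C)CC[C@@H]2OC(C)=O | intermediate
20 | target (1R,3R,4E,7E,11S,12R) | C=C1C(=O)O[C@]2(C)CC[C@@H]1C[C@@H](O)/C(C)=C/C/C=C(\C)CC[C@@H]2OC(C)=O | target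

## Summary

Total steps: 17 (2 for linchpin 4, 15 on the main line).
Longest linear sequence: 15 steps, from (R)-limonene (steps 3–17).

Steps most likely to fail, each with a fallback that changes the approach:

1. **Step 11 (epoxy-acid → ε-lactone).** The vinyl group also activates C11, so 8-endo or SN2′ attack, or SN1 loss of C12 integrity, could compete. Fallback: move the lactonisation to the 2,3-epoxy-alcohol stage. Oxidise the isopropenyl group of 9 (SeO2/MnO2, then NaClO2) and cyclise with Ti(OiPr)4, which templates C3-selective opening with inversion at C12. Then rebuild the vinyl carbinol from the resulting 10,11-diol by selective primary-alcohol oxidation and non-basic Takai–Lombardo methylenation.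

2. **Step 9 (late SeO2 oxidation).** The acid-labile vinyl epoxide and acetal may not survive, and yields are typically moderate. Fallback: functionalise C16 at the outset instead of by late C–H oxidation. Metalate limonene with n-BuLi/TMEDA, trap with B(OMe)3/H2O2 to give limonen-10-ol, carry it as a TBDPS ether through steps 3–8, then unveil with TBAF, MnO2 and NaClO2.

3. **Step 15 (NHK macrocyclisation).** Oligomerisation or low conversion is possible at the hindered α-methyl vinyl iodide. Fallback: swap the order of the two couplings. Hydrolyse the acetal of 15 and run an intermolecular (Kishi-type asymmetric) NHK with excess 4 to set C3. Then close the 14-membered ring by intramolecular B-alkyl Suzuki coupling (9-BBN on the C9=C10 vinyl, Pd). This also removes steps 16–17.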